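Abbreviations: TBS = tert-butyldimethylsilyl, TES = triethylsilyl, TMS = trimethylsilyl, Ts = 4-methylbenzenesulfonyl, Ms = methanesulfonyl, CBS = Corey–Bakshi–Shibata. Germacrane numbering (C1–C15) is used for every intermediate.

## Analysis of the target

The target is a germacrane-type sesquiterpene lactone. Its ten-membered carbocycle C1–C10 is bridged by an ether oxygen between C1 and C4 (oxolane O/C1/C2/C3/C4) and fused across C6–C7 to a butenolide (C6, C7, C11, C12, O). The exocyclic C5=C6 bond (5E, C4 cis to C7) makes C5=C6–C7=C11–C12=O one conjugated enol-lactone system. C13 is the acetoxymethyl carbon on C11, C14 the methyl on C10 and C15 the methyl on C4.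

There are four stereocentres, C1 (S), C4 (S), C8 (S) and C10 (R); C4 and C10 are fully substituted carbinol carbons. O8 and O10 are 1,3-syn along C7–C8–C9–C10–C1, and O10 and the ether oxygen on C1 are anti across C10–C1. From the descriptors, H-1 and the C4 methyl lie on opposite faces of the oxolane, so the ring bonds C1–C10 and C4–C5 are trans across the five-membered ring.

The sensitive groups are the enol lactone (an acyl enol ether, opened by base and nucleophiles), the allylic C13 acetate on the butenolide, the angelate (Z to E isomerisation under nucleophilic catalysis) and the free tertiary C10–OH next to the ether carbon C1.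

The synthesis is hard for three reasons. A medium ring has to be closed. The ether bridge has a configuration that cannot be left to thermodynamics. The oxidation pattern around C5–C7 and C11–C13 tolerates no organometallic chemistry.

The strategy rests on one feature. Among the ten ring bonds only C2–C3 joins two carbons that carry neither a heteroatom nor unsaturation, and it sits between the two ether carbons. Written as a (Z)-C2=C3 alkene, it turns the ten-membered ring into a metathesis product and the oxolane into the cyclisation product of a (Z)-2-ene-1,4-diol. The dienolide is the oxidised form of a 2,3,4-trisubstituted furan whose free α-position is C12.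

## Retrosynthetic reasoning

**Ester bonds at C8 and C13.** The angelate and the acetate of 41 are removed first, giving 38 and 39, then the triol 37. They come last in the forward sense because the angelate isomerises easily and the C13 acetate is an allylic electrophile. The forward steps need a primary-selective acetylation and an esterification of the hindered C8–OH that leaves the (Z)-alkene of 39 intact.

**O–Si bonds.** Triol 37 is traced to the tris-silyl ether 36. Silyl ethers are chosen because fluoride removes them without touching the enol lactone.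

**C12=O and C5=C6.** The dienolide of 36 is cut back through the lactol 34 to the furan 32. The furan holds the C6–C7 cis junction, survives bases, hydrides and metathesis, and has only one α-hydrogen (C12–H). Forward, photooxygenation across C6/C12 with base-induced opening fixes the carbonyl at C12, and dehydration of C6–OH against C5–H gives the exocyclic alkene.

**C2–C3 saturation.** Oxolane 32 is traced to the 2,5-dihydrofuran 31 so that the bond made by metathesis reappears. Forward, a hydrogenation that spares the furan is needed.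

**O–C1 bond.** The ether is opened at the secondary carbon C1, giving diol 29 (through sulfonate 30). The tertiary C4–O bond is kept, because only a secondary carbon can be substituted with clean inversion. Forward, the C4 alkoxide must displace the activated C1 oxygen by SN2.

**C2=C3 bond.** The cyclodecene 29 is opened to the diene diol 28. This is the only ring bond whose formation creates no stereocentre and needs no functional group that the target lacks.

**C1 carbinol and C1–C2.** Alcohol 28 is traced to enone 27, the carbinols 26, aldehyde 25, diol 24 and the fully silylated 23. Making the C1 carbinol last by reagent-controlled reduction avoids a protecting group on it.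

**C8 carbinol and C7–C8.** Silyl ether 23 goes back to alcohol 22, ketone 21 and carbinol 20, which is cut between C7 and C8 into the furyllithium 19 (from bromide 12) and aldehyde 18. This divides the molecule into two halves of similar size, each with one quaternary carbinol.

**Furan half.** Bromide 12 is traced to epoxide 10 by removing one vinyl carbon, and 10 to bromofuran 5 and tosylate 7 (C5–C6 bond). The bromine first directs lithiation to C6 and later becomes the C7 nucleophile. 5 comes from 1 through 4.

**Chain half.** Aldehyde 18 comes from dithiane 17, made from epoxide 13 and 14 (C8–C9 bond, with 14 as the formyl anion). Both 13 and 7 derive from 6, so C4 and C10 come from the same chiral-pool epoxide.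

## Alternatives that were turned down

**Alternative 1:** The O–C1 bond and the C5=C6 alkene are both traced to epoxides (C4–C5 and C1–C10) on a preformed ten-membered ring that already holds the butenolide with C6–H. In the forward step DBU removes the γ-proton at C6 and the 2-oxidofuran expels the C5–O bond (vinylogous E1cB). The freed C4 alkoxide opens the other epoxide at C1 (5-exo, inversion) to give A1, the 8,13-bis-TBS ether of the deacylated target.
- For it: one operation builds dienolide and oxolane, C10–OH needs no protection, and no furan oxidation or late dehydration is needed. C1 is set by the same kind of stereospecific inversion. On these points it is as strong as or stronger than the chosen route.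
- Against it: C1, C4 and C10 would all depend on face-selective epoxidation of two trisubstituted alkenes on a ten-membered ring of unknown conformation. The 1,10-epoxide must have the face that leads to the trans bridge. The ring itself still has to be made. The same dienolate can expel the C13 oxygen in a competing vinylogous elimination.
- Comparison: in place of the short cascade, the chosen strategy offers a ring closure that creates no stereocentre and four stereocentres fixed on open-chain intermediates.

**Alternative 2:** The C6–C7 bond and the lactone C12–O bond are cut. Forward, CrCl2 with catalytic NiCl2 (zerovalent nickel inserts into the C7 enol triflate, transmetalation gives a trivalent alkenylchromium) adds C7 to the C6 aldehyde, and the C6 alkoxide lactonises onto the cis methyl ester to give A2.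
- For it: this closure is among the most dependable for medium rings and is very chemoselective. Ring and butenolide form together, and no free allylic alcohols or furan oxidation are needed. In functional-group tolerance it is at least equal to metathesis.
- Against it: A2 is a 5,6-dihydro butenolide. C5=C6 must still be introduced by a dehydrogenation through the γ-dienolate, which can again lose the C13 substituent, and a C6 stereocentre is made only to be destroyed. The oxolane would already be present, so the macrocyclisation has to pay for the strain of the trans bridge. A tetrasubstituted enol triflate of defined geometry and a large excess of chromium are required.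
- Comparison: the chosen route closes the ring before the strained ether exists and draws the dienolide oxidation level from the furan in two steps.

**Alternative 3:** The tertiary O–C4 bond is cut. Forward, a mild acid activates the 4,5-epoxide and the C1 hydroxyl attacks C4 across the ring (5-exo, inversion at C4) to give A3, whose C5 hydroxyl is later eliminated towards C6.
- For it: attack at the more substituted epoxide carbon is the favoured mode under acid, C1 is never disturbed, and the later dehydration is easy. It is short.
- Against it: the configuration at C4 would be decided at a tertiary carbon under acid, where bond breaking runs ahead of bond making. Any cation character lets the ring close to the less strained cis-bridged epimer, the outcome this target excludes. Hydride or alkyl shifts of the trisubstituted epoxide compete, acid endangers the tertiary TES ether, and three stereocentres (C4, C5, C6) must be controlled to deliver one.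
- Comparison: the chosen route forms the ether at the secondary C1 with an alkoxide under basic, kinetic conditions and never breaks a bond at C4.

Key step: step 18

Remark: the configuration is taken exactly as specified, (1S,4S,8S,10R); in it C10 and C5 are trans on the oxolane, so the ether bridge is strained and is planned as a kinetically controlled SN2 closure (the C1 epimer with a cis bridge would follow from the other CBS enantiomer in step 17).

## Route

Step 1
Reactants: 1 3,4-dibromofuran
Product: 4 (4-bromofuran-3-yl)methanol, via 3-bromo-4-lithiofuran 2 (not isolated), via 4-bromofuran-3-carbaldehyde 3 (not isolated)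
Conditions: n-BuLi (1.0 equiv), Et2O, −78 °C; DMF, −78 to 0 °C; then MeOH, NaBH4, 0 °C
Reagents that add atoms: N,N-dimethylformamide CN(C)C=O
Why: Bromine–lithium exchange on one of two equivalent C–Br bonds gives a 3-lithiofuran that is stable at −78 °C; formylation and in-flask borohydride reduction are standard.

Step 2
Reactants: 4 (4-bromofuran-3-yl)methanol
Product: 5 3-bromo-4-[(tert-butyldimethylsilyloxy)methyl]furan
Conditions: TBSCl, imidazole, CH2Cl2, rt
Reagents that add atoms: tert-butyldimethylsilyl chloride CC(C)(C)[Si](C)(C)Cl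
Why: Standard silylation of a primary alcohol; this oxygen becomes O13.

Step 3
Reactants: 6 (S)-2-methylglycidol
Product: 7 [(2R)-2-methyloxiran-2-yl]methyl 4-methylbenzenesulfonate
Conditions: TsCl, Et3N, DMAP (cat.), CH2Cl2, 0 °C
Reagents that add atoms: 4-methylbenzenesulfonyl chloride Cc1ccc(cc1)S(=O)(=O)Cl
Why: Sulfonylation of the primary alcohol leaves the quaternary epoxide carbon untouched; the descriptor changes from S to R only through CIP priorities.

Step 4
Reactants: 5 3-bromo-4-[(tert-butyldimethylsilyloxy)methyl]furan; 7 [(2R)-2-methyloxiran-2-yl]methyl 4-methylbenzenesulfonate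
Product: 10 3-bromo-4-[(tert-butyldimethylsilyloxy)methyl]-2-{[(2R)-2-methyloxiran-2-yl]methyl}furan, via 2-lithiofuran 8 (not isolated), via hydroxy tosylate 9 (not isolated)
Conditions: LiN(i-Pr)2, THF, −78 °C; 7, BF3·OEt2, −78 °C; then K2CO3, MeOH, rt
Reagents that add atoms: none
Why: Bromine-directed ortho-lithiation removes C6–H rather than C12–H; BF3-assisted opening of the epoxide at its CH2 carbon forms C5–C6, and Williamson closure of the tertiary alkoxide onto the primary tosylate transposes the epoxide without touching C4.

Step 5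
Reactants: 10 3-bromo-4-[(tert-butyldimethylsilyloxy)methyl]-2-{[(2R)-2-methyloxiran-2-yl]methyl}furan
Product: 12 3-bromo-4-[(tert-butyldimethylsilyloxy)methyl]-2-[(2R)-2-methyl-2-(trimethylsilyloxy)but-3-enyl]furan, via lithium alkoxide 11 (not isolated)
Conditions: Me3S+ I− (4 equiv), n-BuLi (3.8 equiv), THF, −10 °C to rt; then TMSCl, 0 °C
Reagents that add atoms: trimethylsulfonium iodide C[S+](C)C.[I-]; trimethylsilyl chloride C[Si](C)(C)Cl
Why: One-carbon homologation of a terminal epoxide to an allylic alcohol by dimethylsulfonium methylide (opening at CH2, then base-induced loss of dimethyl sulfide); the tertiary alkoxide is silylated in the same flask and C4 (R) is not involved.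

Step 6
Reactants: 6 (S)-2-methylglycidol
Product: 13 triethyl{[(2R)-2-methyloxiran-2-yl]methoxy}silane
Conditions: TESCl, imidazole, CH2Cl2, 0 °C
Reagents that add atoms: triethylsilyl chloride CC[Si](CC)(CC)Cl
Why: Standard silylation; protection prevents Payne rearrangement of the epoxy alkoxide in step 7.

Step 7
Reactants: 14 1,3-dithiane; 13 triethyl{[(2R)-2-methyloxiran-2-yl]methoxy}silane
Product: 17 2-[(2R)-2-methyl-2,3-bis(triethylsilyloxy)propyl]-1,3-dithiane, via 2-lithio-1,3-dithiane 15 (not isolated), via lithium alkoxide 16 (not isolated)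
Conditions: n-BuLi, THF, −30 °C; 13, −30 to 0 °C; then TESOTf, −78 to 0 °C
Reagents that add atoms: triethylsilyl trifluoromethanesulfonate CC[Si](CC)(CC)OS(=O)(=O)C(F)(F)F
Why: Corey–Seebach umpolung: the lithiated dithiane opens the 2,2-disubstituted epoxide at CH2 (C8–C9 bond) and the tertiary alkoxide is trapped as its TES ether; C10 keeps the configuration of 6.

Step 8
Reactants: 17 2-[(2R)-2-methyl-2,3-bis(triethylsilyloxy)propyl]-1,3-dithiane
Product: 18 (3R)-3-methyl-3,4-bis(triethylsilyloxy)butanal
Conditions: MeI, CaCO3, MeCN/H2O (9:1), 45 °C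
Reagents that add atoms: water O
Why: S-Alkylative dithiane hydrolysis under carbonate buffering, which should spare both TES ethers.

Step 9
Reactants: 12 3-bromo-4-[(tert-butyldimethylsilyloxy)methyl]-2-[(2R)-2-methyl-2-(trimethylsilyloxy)but-3-enyl]furan; 18 (3R)-3-methyl-3,4-bis(triethylsilyloxy)butanal
Product: 20 furyl carbinol (4R,10R; both C8 epimers) with C7–CH(OH)–CH2–C(CH3)(OTES)–CH2OTES, via 3-furyllithium 19 (not isolated)
Conditions: n-BuLi (1.05 equiv), Et2O, −78 °C; then 18, −78 °C; aq. NH4Cl
Reagents that add atoms: none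
Why: Bromine–lithium exchange at −78 °C (below the temperature at which 3-lithiofurans isomerise) and 1,2-addition to the aldehyde form C7–C8; the C8 mixture is corrected in steps 10 and 11.

Step 10
Reactants: 20 furyl carbinol (4R,10R; both C8 epimers)
Product: 21 furyl ketone (4R,10R) with C8=O
Conditions: Dess–Martin periodinane, NaHCO3, CH2Cl2, 0 °C to rt
Reagents that add atoms: none
Why: Buffered Dess–Martin oxidation of a secondary alcohol; silyl ethers and the vinyl group are inert.

Step 11
Reactants: 21 furyl ketone (4R,10R)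
Product: 22 (4R,8S,10R)-furyl carbinol
Conditions: (R)-2-methyl-CBS-oxazaborolidine (1 equiv), catecholborane, toluene, −40 °C
Reagents that add atoms: none
Why: CBS reduction with the furan ring as the large and the C9 methylene as the small substituent, so the (R)-catalyst should give (8S); catecholborane does not hydroborate the vinyl group.

Step 12
Reactants: 22 (4R,8S,10R)-furyl carbinol
Product: 23 (4R,8S,10R)-8-O-TBS ether (1-OTES, 4-OTMS, 10-OTES, 13-OTBS)
Conditions: TBSOTf, 2,6-lutidine, CH2Cl2, −78 to −20 °C
Reagents that add atoms: tert-butyldimethylsilyl trifluoromethanesulfonate CC(C)(C)[Si](C)(C)OS(=O)(=O)C(F)(F)F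
Why: Silyl triflate silylation of a hindered secondary alcohol.

Step 13
Reactants: 23 (4R,8S,10R)-8-O-TBS ether
Product: 24 (4R,8S,10R)-1,4-diol (primary C1–OH and tertiary C4–OH free)
Conditions: PPTS (0.2 equiv), MeOH/CH2Cl2 (1:1), 0 °C
Reagents that add atoms: none
Why: Acid-catalysed methanolysis follows silyl lability: the primary TES and the tertiary TMS ethers are cleaved, while the tertiary TES and both TBS ethers should remain.

Step 14
Reactants: 24 (4R,8S,10R)-1,4-diol
Product: 25 (2R,4S)-4-(tert-butyldimethylsilyloxy)-2-methyl-2-(triethylsilyloxy)butanal carrying the furan at C4 of the butanal (C1 aldehyde; 4R,8S,10R)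
Conditions: Dess–Martin periodinane, NaHCO3, CH2Cl2, 0 °C
Reagents that add atoms: none
Why: Dess–Martin oxidation of the primary alcohol; the tertiary allylic C4–OH cannot be oxidised and the α-quaternary aldehyde cannot epimerise.

Step 15
Reactants: 25 C1 aldehyde (4R,8S,10R)
Product: 26 C1 vinyl carbinols (4R,8S,10R; both C1 epimers)
Conditions: CH2=CHMgBr (3 equiv), THF, −78 to −40 °C; aq. NH4Cl at −40 °C
Reagents that add atoms: vinylmagnesium bromide C=C[Mg]Br
Why: Grignard addition to a non-enolisable aldehyde forms C1–C2; one equivalent is consumed by C4–OH, and a cold quench prevents TES migration from O10 to the C1 alkoxide.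

Step 16
Reactants: 26 C1 vinyl carbinols (4R,8S,10R)
Product: 27 vinyl ketone (4R,8S,10R) with C1=O
Conditions: Dess–Martin periodinane, NaHCO3, CH2Cl2, 0 °C; used at once
Reagents that add atoms: none
Why: Dess–Martin oxidation of an allylic alcohol to the enone under neutral conditions that do not trigger conjugate addition.

Step 17
Reactants: 27 vinyl ketone (4R,8S,10R)
Product: 28 2-[(2R)-2-hydroxy-2-methylbut-3-enyl]-3-[(1S,3R,4R)-1-(tert-butyldimethylsilyloxy)-4-hydroxy-3-methyl-3-(triethylsilyloxy)hex-5-enyl]-4-[(tert-butyldimethylsilyloxy)methyl]furan (1R,4R,8S,10R)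
Conditions: (S)-2-methyl-CBS-oxazaborolidine (1 equiv), catecholborane, toluene/CH2Cl2, −78 °C
Reagents that add atoms: none
Why: CBS 1,2-reduction of the enone with the fully substituted C10 as the large and vinyl as the small group, so the (S)-catalyst should give (1R); Felkin–Anh attack anti to the C10–OTES bond has the same sense (matched).

Step 18
Reactants: 28 furan-linked bis-allylic diol diene (1R,4R,8S,10R)
Product: 29 furan-fused (Z)-cyclodecene-1,4-diol (1R,2Z,4R,8S,10R; 8-OTBS, 10-OTES, 13-OTBS)
Conditions: second-generation Grubbs catalyst (H2IMes)(PCy3)Cl2Ru=CHPh (15 mol %), 1,4-benzoquinone (30 mol %), toluene (0.001 M), 80 °C, argon purge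
Reagents that add atoms: none
Why: After phosphine loss the ruthenium benzylidene should load onto the vinyl group at C1 (a secondary allylic alcohol, less hindered than the vinyl on quaternary C4, with the free hydroxyl known to speed this exchange); the resulting C2 alkylidene undergoes intramolecular [2+2] cycloaddition with the C4 vinyl group, and cycloreversion of the ruthenacyclobutane expels ethene and forms C2=C3. The closest known reaction type is ring-closing metathesis to ten-membered carbocycles and lactones flanked by allylic oxygen substituents. The ten-membered ring is closed by this one endocyclic C=C bond; ring closure is helped by the furan, which fixes C5 and C8 cis on C6=C7, and by the two fully substituted carbons C4 and C10. No stereocentre is formed, and C1, C4, C8 and C10 are carried through unchanged. The step needs three selectivities: ring closure over oligomerisation (high dilution), the (Z)-alkene over the (E)-alkene, and no isomerisation of the allylic alcohols to ketones by ruthenium hydrides (benzoquinone). The (Z)-geometry is expected because the catalyst equilibrates the alkene by secondary metathesis and an (E)-C2=C3 would turn the substituents of the branched carbons C1 and C4 into a ring that already holds the flat furan. The strained ether bridge does not yet exist, so the macrocyclisation does not pay for it. Only the (Z)-2-ene-1,4-diol can close to the dihydrofuran in step 19.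

Step 19
Reactants: 29 furan-fused (Z)-cyclodecene-1,4-diol (1R,2Z,4R,8S,10R)
Product: 31 1,4-epoxy-bridged 2,5-dihydrofuran (1S,4R,8S,10R), via C1 mesylate 30 (not isolated)
Conditions: MsCl (1.1 equiv), Et3N, CH2Cl2, −40 °C; crude mesylate in THF, KN(SiMe3)2, −78 to 0 °C
Reagents that add atoms: none
Why: Selective sulfonylation of the secondary allylic C1–OH (the tertiary C4–OH is slower) followed by intramolecular Williamson etherification, 5-exo-tet, by the C4 alkoxide with inversion at C1 to give (1S); the (Z)-alkene holds O4 next to C1 and C4 is not touched.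

Step 20
Reactants: 31 1,4-epoxy-bridged 2,5-dihydrofuran (1S,4R,8S,10R)
Product: 32 1,4-epoxy-bridged oxolane fused furan (1S,4S,8S,10R)
Conditions: 2-nitrobenzenesulfonohydrazide, Et3N, CH2Cl2, rt
Reagents that add atoms: none
Why: Diimide syn-hydrogenation of the cis-disubstituted ring alkene; the aromatic furan and the silyl ethers are inert, and the C4 descriptor changes from R to S only by priority.

Step 21
Reactants: 32 1,4-epoxy-bridged oxolane fused furan (1S,4S,8S,10R)
Product: 34 γ-hydroxybutenolide (C12=O; C6 hemiketal as an epimer mixture), via furan endoperoxide 33 (not isolated)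
Conditions: O2, hν (visible), tetraphenylporphyrin (cat.), i-Pr2NEt, CH2Cl2, −78 °C, then rt
Reagents that add atoms: oxygen O=O
Why: [4+2] cycloaddition of singlet oxygen across C6/C12, then Kornblum–DeLaMare-type base-induced opening by loss of the only α-hydrogen (C12–H), places the carbonyl at C12 and the hydroxyl at C6 regiospecifically.

Step 22
Reactants: 34 γ-hydroxybutenolide
Product: 36 (1S,4S,5E,8S,10R)-8,13-bis-O-TBS-10-O-TES dienolide, via C6 mesylate 35 (not isolated)
Conditions: MsCl, Et3N, CH2Cl2, −20 to 0 °C
Reagents that add atoms: none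
Why: Dehydration of the tertiary lactol through its sulfonate (E1-type elimination via the acyloxy-stabilised cation); only C5 has β-hydrogens, and the ring should hold C4 cis to C7, which is the (5E) geometry.

Step 23
Reactants: 36 (1S,4S,5E,8S,10R)-8,13-bis-O-TBS-10-O-TES dienolide
Product: 37 (1S,4S,5E,8S,10R)-1,4-epoxy-8,10,13-trihydroxygermacra-5,7(11)-dien-6,12-olide
Conditions: HF·pyridine, pyridine, THF, 0 °C to rt
Reagents that add atoms: none
Why: Buffered fluoride desilylation removes the primary and secondary TBS and the tertiary TES ethers without opening the enol lactone.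

Step 24
Reactants: 37 triol
Product: 38 13-O-acetyl derivative of 37 (8-OH and 10-OH free)
Conditions: Ac2O (1.1 equiv), 2,4,6-collidine, CH2Cl2, −20 °C
Reagents that add atoms: acetic anhydride CC(=O)OC(C)=O
Why: Chemoselective acylation, primary over hindered secondary over tertiary, with a weak non-nucleophilic base at low temperature.

Step 25
Reactants: 38 13-O-acetyl derivative of 37; 39 angelic acid
Product: 41 (1S,4S,5E,8S,10R)-13-acetoxy-8-angeloyloxy-1,4-epoxy-10-hydroxygermacra-5,7(11)-dien-6,12-olide, via angelic 2,4,6-trichlorobenzoic anhydride 40 (not isolated)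
Conditions: 39, 2,4,6-trichlorobenzoyl chloride, Et3N, toluene, rt; then 38, toluene, 80 °C (no DMAP)
Reagents that add atoms: none
Why: Mixed-anhydride (Yamaguchi-type) esterification without a nucleophilic catalyst, the usual way to make angelates without isomerisation to tiglates; the tertiary C10–OH does not react.

## Compound list

1 | 3,4-dibromofuran | Brc1cocc1Br | starting material
2 | 3-bromo-4-lithiofuran | [Li]c1cocc1Br | intermediate
3 | 4-bromofuran-3-carbaldehyde | O=Cc1cocc1Br | intermediate
4 | (4-bromofuran-3-yl)methanol | OCc1cocc1Br | intermediate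
5 | 3-bromo-4-[(tert-butyldimethylsilyloxy)methyl]furan | CC(C)(C)[Si](C)(C)OCc1cocc1Br | intermediate
6 | (S)-2-methylglycidol | C[C@]1(CO)CO1 | starting material
7 | [(2R)-2-methyloxiran-2-yl]methyl 4-methylbenzenesulfonate | C[C@]1(COS(=O)(=O)c2ccc(C)cc2)CO1 | intermediate
8 | 3-bromo-4-[(tert-butyldimethylsilyloxy)methyl]-2-lithiofuran | CC(C)(C)[Si](C)(C)OCc1coc([Li])c1Br | intermediate
9 | (2R)-3-{3-bromo-4-[(tert-butyldimethylsilyloxy)methyl]furan-2-yl}-2-hydroxy-2-methylpropyl 4-methylbenzenesulfonate | C[C@](O)(COS(=O)(=O)c1ccc(C)cc1)Cc1occ(CO[Si](C)(C)C(C)(C)C)c1Br | intermediate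
10 | 3-bromo-4-[(tert-butyldimethylsilyloxy)methyl]-2-{[(2R)-2-methyloxiran-2-yl]methyl}furan | C[C@@]1(Cc2occ(CO[Si](C)(C)C(C)(C)C)c2Br)CO1 | intermediate
11 | lithium (2R)-1-{3-bromo-4-[(tert-butyldimethylsilyloxy)methyl]furan-2-yl}-2-methylbut-3-en-2-olate | C=C[C@](C)([O-])Cc1occ(CO[Si](C)(C)C(C)(C)C)c1Br.[Li+] | intermediate
12 | 3-bromo-4-[(tert-butyldimethylsilyloxy)methyl]-2-[(2R)-2-methyl-2-(trimethylsilyloxy)but-3-enyl]furan | C=C[C@](C)(O[Si](C)(C)C)Cc1occ(CO[Si](C)(C)C(C)(C)C)c1Br | intermediate
13 | triethyl{[(2R)-2-methyloxiran-2-yl]methoxy}silane | C[C@]1(CO[Si](CC)(CC)CC)CO1 | intermediate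
14 | 1,3-dithiane | C1CSCSC1 | starting material
15 | 2-lithio-1,3-dithiane | [Li]C1SCCCS1 | intermediate
16 | lithium (2R)-1-(1,3-dithian-2-yl)-2-methyl-3-(triethylsilyloxy)propan-2-olate | C[C@]([O-])(CO[Si](CC)(CC)CC)CC1SCCCS1.[Li+] | intermediate
17 | 2-[(2R)-2-methyl-2,3-bis(triethylsilyloxy)propyl]-1,3-dithiane | C[C@](O[Si](CC)(CC)CC)(CO[Si](CC)(CC)CC)CC1SCCCS1 | intermediate
18 | (3R)-3-methyl-3,4-bis(triethylsilyloxy)butanal | O=CC[C@@](C)(O[Si](CC)(CC)CC)CO[Si](CC)(CC)CC | intermediate
19 | 4-[(tert-butyldimethylsilyloxy)methyl]-3-lithio-2-[(2R)-2-methyl-2-(trimethylsilyloxy)but-3-enyl]furan | C=C[C@](C)(O[Si](C)(C)C)Cc1occ(CO[Si](C)(C)C(C)(C)C)c1[Li] | intermediate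
20 | 2-[(2R)-2-methyl-2-(trimethylsilyloxy)but-3-enyl]-3-[(3R)-1-hydroxy-3-methyl-3,4-bis(triethylsilyloxy)butyl]-4-[(tert-butyldimethylsilyloxy)methyl]furan (both C8 epimers) | C=C[C@](C)(O[Si](C)(C)C)Cc1occ(CO[Si](C)(C)C(C)(C)C)c1C(O)C[C@@](C)(O[Si](CC)(CC)CC)CO[Si](CC)(CC)CC | intermediate
21 | (3R)-1-{2-[(2R)-2-methyl-2-(trimethylsilyloxy)but-3-enyl]-4-[(tert-butyldimethylsilyloxy)methyl]furan-3-yl}-3-methyl-3,4-bis(triethylsilyloxy)butan-1-one | C=C[C@](C)(O[Si](C)(C)C)Cc1occ(CO[Si](C)(C)C(C)(C)C)c1C(=O)C[C@@](C)(O[Si](CC)(CC)CC)CO[Si](CC)(CC)CC | intermediate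
22 | 2-[(2R)-2-methyl-2-(trimethylsilyloxy)but-3-enyl]-3-[(1S,3R)-1-hydroxy-3-methyl-3,4-bis(triethylsilyloxy)butyl]-4-[(tert-butyldimethylsilyloxy)methyl]furan | C=C[C@](C)(O[Si](C)(C)C)Cc1occ(CO[Si](C)(C)C(C)(C)C)c1[C@@H](O)C[C@@](C)(O[Si](CC)(CC)CC)CO[Si](CC)(CC)CC | intermediate
23 | 2-[(2R)-2-methyl-2-(trimethylsilyloxy)but-3-enyl]-3-[(1S,3R)-1-(tert-butyldimethylsilyloxy)-3-methyl-3,4-bis(triethylsilyloxy)butyl]-4-[(tert-butyldimethylsilyloxy)methyl]furan | C=C[C@](C)(O[Si](C)(C)C)Cc1occ(CO[Si](C)(C)C(C)(C)C)c1[C@@H](O[Si](C)(C)C(C)(C)C)C[C@@](C)(O[Si](CC)(CC)CC)CO[Si](CC)(CC)CC | intermediate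
24 | 2-[(2R)-2-hydroxy-2-methylbut-3-enyl]-3-[(1S,3R)-1-(tert-butyldimethylsilyloxy)-4-hydroxy-3-methyl-3-(triethylsilyloxy)butyl]-4-[(tert-butyldimethylsilyloxy)methyl]furan | C=C[C@](C)(O)Cc1occ(CO[Si](C)(C)C(C)(C)C)c1[C@@H](O[Si](C)(C)C(C)(C)C)C[C@@](C)(O[Si](CC)(CC)CC)CO | intermediate
25 | (2R,4S)-4-(tert-butyldimethylsilyloxy)-4-{2-[(2R)-2-hydroxy-2-methylbut-3-enyl]-4-[(tert-butyldimethylsilyloxy)methyl]furan-3-yl}-2-methyl-2-(triethylsilyloxy)butanal | C=C[C@](C)(O)Cc1occ(CO[Si](C)(C)C(C)(C)C)c1[C@@H](O[Si](C)(C)C(C)(C)C)C[C@@](C)(O[Si](CC)(CC)CC)C=O | intermediate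
26 | 2-[(2R)-2-hydroxy-2-methylbut-3-enyl]-3-[(1S,3R)-1-(tert-butyldimethylsilyloxy)-4-hydroxy-3-methyl-3-(triethylsilyloxy)hex-5-enyl]-4-[(tert-butyldimethylsilyloxy)methyl]furan (both C1 epimers) | C=C[C@](C)(O)Cc1occ(CO[Si](C)(C)C(C)(C)C)c1[C@@H](O[Si](C)(C)C(C)(C)C)C[C@@](C)(O[Si](CC)(CC)CC)C(O)C=C | intermediate
27 | (4R,6S)-6-(tert-butyldimethylsilyloxy)-6-{2-[(2R)-2-hydroxy-2-methylbut-3-enyl]-4-[(tert-butyldimethylsilyloxy)methyl]furan-3-yl}-4-methyl-4-(triethylsilyloxy)hex-1-en-3-one | C=C[C@](C)(O)Cc1occ(CO[Si](C)(C)C(C)(C)C)c1[C@@H](O[Si](C)(C)C(C)(C)C)C[C@@](C)(O[Si](CC)(CC)CC)C(=O)C=C | intermediate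
28 | 2-[(2R)-2-hydroxy-2-methylbut-3-enyl]-3-[(1S,3R,4R)-1-(tert-butyldimethylsilyloxy)-4-hydroxy-3-methyl-3-(triethylsilyloxy)hex-5-enyl]-4-[(tert-butyldimethylsilyloxy)methyl]furan (1R,4R,8S,10R) | CC(C)(C)[Si](C)(C)O[C@@H](C[C@@](C)(O[Si](CC)(CC)CC)[C@H](O)C=C)c1c(CO[Si](C)(C)C(C)(C)C)coc1C[C@@](C)(O)C=C | intermediate
29 | furan-fused (Z)-cyclodecene-1,4-diol (1R,2Z,4R,8S,10R; 8-OTBS, 10-OTES, 13-OTBS) | CC(C)(C)[Si](C)(C)O[C@H]1C[C@@](C)(O[Si](CC)(CC)CC)[C@H](O)/C=C\[C@](C)(O)Cc2occ(CO[Si](C)(C)C(C)(C)C)c21 | intermediate
30 | C1 methanesulfonate of 29 (1R,2Z,4R,8S,10R) | CC(C)(C)[Si](C)(C)O[C@H]1C[C@@](C)(O[Si](CC)(CC)CC)[C@H](OS(C)(=O)=O)/C=C\[C@](C)(O)Cc2occ(CO[Si](C)(C)C(C)(C)C)c21 | intermediate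
31 | 1,4-epoxy-bridged 2,5-dihydrofuran fused furan (1S,4R,8S,10R; 8-OTBS, 10-OTES, 13-OTBS) | CC(C)(C)[Si](C)(C)O[C@H]1C[C@@](C)(O[Si](CC)(CC)CC)[C@@H]2C=C[C@@](C)(Cc3occ(CO[Si](C)(C)C(C)(C)C)c31)O2 | intermediate
32 | 1,4-epoxy-bridged oxolane fused furan (1S,4S,8S,10R; 8-OTBS, 10-OTES, 13-OTBS) | CC(C)(C)[Si](C)(C)O[C@H]1C[C@@](C)(O[Si](CC)(CC)CC)[C@@H]2CC[C@@](C)(Cc3occ(CO[Si](C)(C)C(C)(C)C)c31)O2 | intermediate
33 | furan endoperoxide of 32 (2,3,7-trioxabicyclo[2.2.1]hept-5-ene across C6 and C12) | CC(C)(C)[Si](C)(C)O[C@H]1C[C@@](C)(O[Si](CC)(CC)CC)[C@@H]2CC[C@@](C)(CC34OOC(O3)C(CO[Si](C)(C)C(C)(C)C)=C41)O2 | intermediate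
34 | γ-hydroxybutenolide (C12=O, C6–OH, C6 epimers; 1S,4S,8S,10R) | CC(C)(C)[Si](C)(C)O[C@H]1C[C@@](C)(O[Si](CC)(CC)CC)[C@@H]2CC[C@@](C)(CC3(O)OC(=O)C(CO[Si](C)(C)C(C)(C)C)=C31)O2 | intermediate
35 | C6 methanesulfonate of 34 | CC(C)(C)[Si](C)(C)O[C@H]1C[C@@](C)(O[Si](CC)(CC)CC)[C@@H]2CC[C@@](C)(CC3(OS(C)(=O)=O)OC(=O)C(CO[Si](C)(C)C(C)(C)C)=C31)O2 | intermediate
36 | (1S,4S,5E,8S,10R)-8,13-bis(tert-butyldimethylsilyloxy)-1,4-epoxy-10-(triethylsilyloxy)germacra-5,7(11)-dien-6,12-olide | CC(C)(C)[Si](C)(C)O[C@H]1C[C@@](C)(O[Si](CC)(CC)CC)[C@@H]2CC[C@@](C)(/C=C3/OC(=O)C(CO[Si](C)(C)C(C)(C)C)=C31)O2 | intermediate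
37 | (1S,4S,5E,8S,10R)-1,4-epoxy-8,10,13-trihydroxygermacra-5,7(11)-dien-6,12-olide | O[C@H]1C[C@@](C)(O)[C@@H]2CC[C@@](C)(/C=C3/OC(=O)C(CO)=C31)O2 | intermediate
38 | (1S,4S,5E,8S,10R)-13-acetoxy-1,4-epoxy-8,10-dihydroxygermacra-5,7(11)-dien-6,12-olide | O[C@H]1C[C@@](C)(O)[C@@H]2CC[C@@](C)(/C=C3/OC(=O)C(COC(C)=O)=C31)O2 | intermediate
39 | angelic acid, (Z)-2-methylbut-2-enoic acid | C/C=C(/C)C(=O)O | starting material
40 | angelic 2,4,6-trichlorobenzoic anhydride | C/C=C(/C)C(=O)OC(=O)c1c(Cl)cc(Cl)cc1Cl | intermediate
41 | (1S,4S,5E,8S,10R)-13-acetoxy-8-angeloyloxy-1,4-epoxy-10-hydroxygermacra-5,7(11)-dien-6,12-olide (CNP0162854.1) | C/C=C(/C)C(=O)O[C@H]1C[C@@](C)(O)[C@@H]2CC[C@@](C)(/C=C3/OC(=O)C(COC(C)=O)=C31)O2 | target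

## Step count and risks

Total: 25 steps. Longest linear sequence: 21 steps (steps 1, 2, 4, 5 and 9 to 25, from 1).

**Step 18 (key step).** The most likely failures are oligomerisation by intermolecular metathesis, formation of the (E)-alkene, and isomerisation of the allylic alcohols by ruthenium hydrides. Both alkenes are hindered and the ring is medium-sized.

Fallback: starting from 28, O1 and O4 are tied together with i-Pr2Si(OTf)2 and 2,6-lutidine at high dilution to give the eleven-membered cyclic diisopropylsilylene acetal F1. Metathesis with the same ruthenium carbene then only has to close a seven-membered 1,3-dioxa-2-silacyclohept-5-ene, which can only be (Z), giving the bicyclic silaketal F2. Buffered fluoride (Bu4NF/AcOH, 0 °C) should cleave the dialkoxysilane faster than the trialkylsilyl ethers, and the route is rejoined at 29.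

**Step 19.** Two processes may interfere. The allylic mesylate may ionise, losing stereospecificity and closing with retention to the less strained cis-bridged C1 epimer. Alternatively the closure may fail altogether, because the trans bridge builds strain in the transition state. If that strain is prohibitive, no ether closure can deliver this diastereomer and only the C1 epimer would be reachable.

Fallback: starting from 29, diimide reduction is done first to give the saturated 1,4-diol F3. Its C1 hydroxyl is mesylated to F4, which is not allylic and cannot ionise. KN(SiMe3)2 in THF then closes the oxolane by clean SN2, and the route is rejoined at 32.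

**Step 4.** The aryllithium may displace the tosylate directly instead of opening the epoxide. That path gives the enantiomeric epoxide and erodes the C4 configuration. Lewis-acid rearrangement of the epoxide is a second risk.

Fallback: starting from 5, the same lithiation is followed by transmetalation with MgBr2·OEt2 and CuI-catalysed opening of the silyl ether 13, which has no leaving group, to give the tertiary alcohol F5. PPTS in MeOH removes the primary TES group to give diol F6. TsCl/Et3N sulfonylates the primary hydroxyl to give 9, which closes with K2CO3 in MeOH, rejoining the route at 10.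

**Step 11.** Poor facial selectivity or very slow reduction is possible, because the ketone is flanked by two ortho substituents on the furan and a neopentyl-type methylene.

Fallback: starting from 21, NaBH4 in MeOH gives both C8 epimers, which are diastereomers and separable by chromatography. The (8S) epimer is 22. The (8R) epimer F7 is re-oxidised with Dess–Martin periodinane to 21 and recycled, so the route continues from 22.

**Step 13.** Loss of the tertiary TES group at C10 or the primary TBS group at C13, or silyl migration from O10 to O1, may accompany the intended cleavage.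

Fallback: starting from 23, Swern conditions ((COCl)2, DMSO, then Et3N, −78 °C) oxidise the primary TES ether directly to the aldehyde F8, in which the C4 TMS ether is kept. K2CO3 in MeOH at 0 °C then removes the TMS group, and the route is rejoined at 25.

## Further compounds

F1 | step 18 | eleven-membered cyclic diisopropylsilylene acetal of 28 linking O1 and O4 (1R,4R,8S,10R) | CC(C)(C)[Si](C)(C)O[C@H]1C[C@@](C)(O[Si](CC)(CC)CC)[C@@H](C=C)O[Si](C(C)C)(C(C)C)O[C@@](C)(C=C)Cc2occ(CO[Si](C)(C)C(C)(C)C)c21
F2 | step 18 | bicyclic silaketal with (Z)-C2=C3 in a 1,3-dioxa-2-silacyclohept-5-ene (1R,2Z,4R,8S,10R) | CC(C)(C)[Si](C)(C)O[C@H]1C[C@@](C)(O[Si](CC)(CC)CC)[C@H]3/C=C\[C@](C)(O[Si](C(C)C)(C(C)C)O3)Cc2occ(CO[Si](C)(C)C(C)(C)C)c21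
F3 | step 19 | furan-fused cyclodecane-1,4-diol, the 2,3-dihydro derivative of 29 (1R,4S,8S,10R) | CC(C)(C)[Si](C)(C)O[C@H]1C[C@@](C)(O[Si](CC)(CC)CC)[C@H](O)CC[C@](C)(O)Cc2occ(CO[Si](C)(C)C(C)(C)C)c21
F4 | step 19 | C1 methanesulfonate of F3 (1R,4S,8S,10R) | CC(C)(C)[Si](C)(C)O[C@H]1C[C@@](C)(O[Si](CC)(CC)CC)[C@H](OS(C)(=O)=O)CC[C@](C)(O)Cc2occ(CO[Si](C)(C)C(C)(C)C)c21
F5 | step 4 | (2R)-1-{3-bromo-4-[(tert-butyldimethylsilyloxy)methyl]furan-2-yl}-2-methyl-3-(triethylsilyloxy)propan-2-ol | C[C@](O)(CO[Si](CC)(CC)CC)Cc1occ(CO[Si](C)(C)C(C)(C)C)c1Br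
F6 | step 4 | (2R)-3-{3-bromo-4-[(tert-butyldimethylsilyloxy)methyl]furan-2-yl}-2-methylpropane-1,2-diol | C[C@](O)(CO)Cc1occ(CO[Si](C)(C)C(C)(C)C)c1Br
F7 | step 11 | (8R) epimer of 22, 3-[(1R,3R)-1-hydroxy-3-methyl-3,4-bis(triethylsilyloxy)butyl] analogue | C=C[C@](C)(O[Si](C)(C)C)Cc1occ(CO[Si](C)(C)C(C)(C)C)c1[C@H](O)C[C@@](C)(O[Si](CC)(CC)CC)CO[Si](CC)(CC)CC
F8 | step 13 | C1 aldehyde with the C4 trimethylsilyl ether retained (4R,8S,10R) | C=C[C@](C)(O[Si](C)(C)C)Cc1occ(CO[Si](C)(C)C(C)(C)C)c1[C@@H](O[Si](C)(C)C(C)(C)C)C[C@@](C)(O[Si](CC)(CC)CC)C=O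
A1 | alternative 1 | 8,13-bis-TBS ether of the deacylated target with free C10–OH | CC(C)(C)[Si](C)(C)O[C@H]1C[C@@](C)(O)[C@@H]2CC[C@@](C)(/C=C3/OC(=O)C(CO[Si](C)(C)C(C)(C)C)=C31)O2
A2 | alternative 2 | macrocyclic 5,6-dihydro butenolide with the oxolane in place (8,13-bis-TBS, one C6 epimer) | CC(C)(C)[Si](C)(C)O[C@H]1C[C@@](C)(O)[C@@H]2CC[C@@](C)(C[C@@H]3OC(=O)C(CO[Si](C)(C)C(C)(C)C)=C31)O2
A3 | alternative 3 | 1,4-bridged oxolane with C5–OH on the 5,6-dihydro butenolide (8,13-bis-TBS, 10-TES) | CC(C)(C)[Si](C)(C)O[C@H]1C[C@@](C)(O[Si](CC)(CC)CC)[C@@H]2CC[C@@](C)([C@H](O)[C@H]3OC(=O)C(CO[Si](C)(C)C(C)(C)C)=C31)O2
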